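## Retrosynthetic overview

1. Helenien ⇒ two Wittig disconnections (C11'=C12', then C11=C12): ε-C15 phosphonium salt 12, C10 dialdehyde 20 and β-C15 phosphonium salt 19, each C15 half already carrying its palmitate.
2. Both C15 halves ⇒ one enone 8 (3'-oxo ε-ring with the complete 7E,9E-dienyl arm and C6' set). Hydride from one face plus acylation gives the ε-half. Hydride from the other face, then base-induced shift of C4=C5 to C5=C6, gives the β-half (C6 is spent after relaying to C3).
3. Enone 8 ⇒ one-carbon ring enlargement of a cyclopentane: 1-siloxybicyclo[3.1.0]hexane 6 ⇐ cyclopropanation of silyl enol ether 5 ⇐ catalytic asymmetric conjugate addition of a dienylzirconocene (from enynol 1) to 2,4,4-trimethylcyclopentenone 3.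
4. Enabling feature: in the ε-ring, C4' is a lone CH between oxygen-bearing C3' and methyl-bearing C5', so C3'(O)–C4'H=C5'(CH3) is a reduced β-methyl enone. C4' can therefore be inserted as a carbenoid carbon into the C3'=C5' enol double bond of a cyclopentanone that already holds C6', quaternary C1' and C2'; the C5' methyl directs cleavage to the ring-fusion bond.
5. Ring order: purchased cyclopentenone → temporary cyclopropane-fused bicycle (step 3) → six-membered ε-ring (step 4); the β-ring is the same ring after double-bond migration (step 12); no other ring is made.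

Key step: step 4

Remark: 2,4,4-trimethylcyclopent-2-en-1-one (3), (2E)-3-methylpent-2-en-4-yn-1-ol (1) and (2E,4E,6E)-2,7-dimethylocta-2,4,6-trienedial (20) are taken as catalogue chemicals. TBS = tert-butyldimethylsilyl, TMS = trimethylsilyl. Locants in the Why lines follow the compound names.

## Route

Step 1
Reactants: 1 (2E)-3-methylpent-2-en-4-yn-1-ol
Product: 2 tert-butyl(dimethyl){[(2E)-3-methylpent-2-en-4-yn-1-yl]oxy}silane
Conditions: TBSCl, imidazole, DMF, 0 °C to rt
Reagents that add atoms: tert-butyl(chloro)dimethylsilane CC(C)(C)[Si](C)(C)Cl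
Why: Imidazole-promoted O-silylation of a primary allylic alcohol; the alkyne C–H and the (E)-olefin are untouched and no stereocentre is involved.

Step 2
Reactants: 2 tert-butyl(dimethyl){[(2E)-3-methylpent-2-en-4-yn-1-yl]oxy}silane; 3 2,4,4-trimethylcyclopent-2-en-1-one
Product: 5 tert-butyl(dimethyl){[(2E,4E)-3-methyl-5-[(1R)-2,5,5-trimethyl-3-(trimethylsilyloxy)cyclopent-2-en-1-yl]penta-2,4-dien-1-yl]oxy}silane, via dienylzirconocene chloride 4 (not isolated)
Conditions: Cp2Zr(H)Cl, CH2Cl2, rt; then CuCl (10 mol %), BINOL/bis(1-phenylethyl)amine phosphoramidite (10 mol %, one antipode of the diastereomer with unlike BINOL and amine configurations), AgOTf (11 mol %), 3, TMSCl, Et2O, 0 °C to rt; Et3N, pentane, filtration through basic alumina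
Reagents that add atoms: chlorotrimethylsilane C[Si](C)(C)Cl
Why: syn-Hydrozirconation of the terminal alkyne fixes the 7E geometry, and the copper(I)/phosphoramidite-catalysed, TMSCl-accelerated asymmetric conjugate addition of the alkenylzirconocene to the cyclic enone (ligand antipode chosen for delivery to the Re face of C3) should set the (R) centre that becomes C6', while O-silylation of the enolate fixes the tetrasubstituted enol ether regiospecifically.

Step 3
Reactants: 5 tert-butyl(dimethyl){[(2E,4E)-3-methyl-5-[(1R)-2,5,5-trimethyl-3-(trimethylsilyloxy)cyclopent-2-en-1-yl]penta-2,4-dien-1-yl]oxy}silane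
Product: 6 (1S,4R,5S)-4-[(1E,3E)-5-(TBSO)-3-methylpenta-1,3-dien-1-yl]-3,3,5-trimethyl-1-(trimethylsilyloxy)bicyclo[3.1.0]hexane
Conditions: Et2Zn (1.5 equiv), CH2I2 (1.5 equiv), CH2Cl2, 0 °C; pyridine, filtration
Reagents that add atoms: diiodomethane ICI
Why: Simmons–Smith cyclopropanation (Et2Zn/CH2I2 variant): the electron-rich silyl enol ether should react well before the diene, the carbenoid adding anti to the dienyl group, so the cis-fused bicycle with the CH2 bridge trans to the side chain is expected (its two new centres are erased in step 4).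

Step 4
Reactants: 6 (1S,4R,5S)-4-[(1E,3E)-5-(TBSO)-3-methylpenta-1,3-dien-1-yl]-3,3,5-trimethyl-1-(trimethylsilyloxy)bicyclo[3.1.0]hexane
Product: 8 (4R)-4-[(1E,3E)-5-(TBSO)-3-methylpenta-1,3-dien-1-yl]-3,5,5-trimethylcyclohex-2-en-1-one, via β-chloroketone 7 (not isolated)
Conditions: FeCl3 (2.2 equiv), pyridine (1 equiv), DMF, 0 °C to rt; then NaOAc, MeOH, 50 °C
Reagents that add atoms: none
Why: Si–O/Fe exchange gives an iron(III) cyclopropanolate (Me3SiCl leaves), inner-sphere electron transfer gives the cyclopropyloxy radical, β-scission of the ring-fusion bond C1–C5 opens the bicycle to the six-membered 3-oxocyclohexyl radical, chlorine transfer from a second FeCl3 gives β-chloroketone 7, and acetate-induced E1cB loss of HCl gives enone 8. The closest known reaction type is the Ito–Saegusa FeCl3 ring enlargement of 1-siloxybicyclo[n.1.0]alkanes to 2-cycloalkenones (one-carbon homologation of cyclic ketones). No ring is closed by bond formation: the cyclohexenone arises by cleavage of the zero-atom bridge of the bicyclo[3.1.0]hexane, the former carbenoid carbon becoming ring C2 (C4' of the target). No surviving stereocentre is created (the C–Cl centre of 7 is destroyed in the elimination), and the existing C4 centre is neither a radical site nor deprotonated by acetate, so it should be carried through unchanged. The step needs cleavage of the internal rather than an external cyclopropane bond, which the methyl group on C5 secures (tertiary versus primary radical), and a single enone regioisomer, which follows because only the hydrogens of the new CH2 can be lost in the E1cB step; DMF-buffered FeCl3 should leave the diene and the silyl ether untouched.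

Step 5
Reactants: 8 (4R)-4-[(1E,3E)-5-(TBSO)-3-methylpenta-1,3-dien-1-yl]-3,5,5-trimethylcyclohex-2-en-1-one
Product: 9 (1R,4R)-4-[(1E,3E)-5-(TBSO)-3-methylpenta-1,3-dien-1-yl]-3,5,5-trimethylcyclohex-2-en-1-ol
Conditions: (S)-Me-CBS (0.2 equiv), catecholborane (1.5 equiv), toluene, −78 °C; MeOH, then aqueous NaOH wash
Reagents that add atoms: none
Why: Corey–Bakshi–Shibata reduction under catalyst control: with the alkenyl arm as the large group, the (S)-catalyst delivers hydride to the Si face of C1 (the face syn to the C4 dienyl group), which should give the (1R) carbinol trans to the side chain, i.e. C3' of the target.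

Step 6
Reactants: 9 (1R,4R)-4-[(1E,3E)-5-(TBSO)-3-methylpenta-1,3-dien-1-yl]-3,5,5-trimethylcyclohex-2-en-1-ol
Product: 10 (1R,4R)-4-[(1E,3E)-5-(TBSO)-3-methylpenta-1,3-dien-1-yl]-3,5,5-trimethylcyclohex-2-en-1-yl hexadecanoate
Conditions: palmitoyl chloride, pyridine, DMAP (cat.), CH2Cl2, 0 °C to rt
Reagents that add atoms: hexadecanoyl chloride CCCCCCCCCCCCCCCC(=O)Cl
Why: DMAP-catalysed O-acylation of the secondary allylic alcohol with retention at C1; the palmitate is the final C3' ester and at the same time shields the acid-labile allylic carbinol.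

Step 7
Reactants: 10 (1R,4R)-4-[(1E,3E)-5-(TBSO)-3-methylpenta-1,3-dien-1-yl]-3,5,5-trimethylcyclohex-2-en-1-yl hexadecanoate
Product: 11 (1R,4R)-4-[(1E,3E)-5-hydroxy-3-methylpenta-1,3-dien-1-yl]-3,5,5-trimethylcyclohex-2-en-1-yl hexadecanoate
Conditions: HF·pyridine, pyridine, THF, 0 °C to rt
Reagents that add atoms: none
Why: Pyridine-buffered HF cleaves the primary allylic silyl ether (fluoride-driven desilylation), while the secondary allylic ester should be stable under these conditions.

Step 8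
Reactants: 11 (1R,4R)-4-[(1E,3E)-5-hydroxy-3-methylpenta-1,3-dien-1-yl]-3,5,5-trimethylcyclohex-2-en-1-yl hexadecanoate
Product: 12 {(2E,4E)-5-[(1R,4R)-4-(hexadecanoyloxy)-2,6,6-trimethylcyclohex-2-en-1-yl]-3-methylpenta-2,4-dien-1-yl}triphenylphosphonium bromide
Conditions: PPh3·HBr (1.05 equiv), CH2Cl2, 0 °C to rt
Reagents that add atoms: triphenylphosphine hydrobromide [Br-].c1ccc(cc1)[PH+](c1ccccc1)c1ccccc1
Why: Conversion of a primary dienylic alcohol into its phosphonium salt (ionisation to a pentadienyl cation and capture by PPh3 at the primary terminus), the usual entry to carotenoid C15 Wittig salts; the ring allylic ester should ionise far more slowly than the alcohol.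

Step 9
Reactants: 8 (4R)-4-[(1E,3E)-5-(TBSO)-3-methylpenta-1,3-dien-1-yl]-3,5,5-trimethylcyclohex-2-en-1-one
Product: 13 (1S,4R)-4-[(1E,3E)-5-(TBSO)-3-methylpenta-1,3-dien-1-yl]-3,5,5-trimethylcyclohex-2-en-1-ol
Conditions: (R)-Me-CBS (0.2 equiv), catecholborane (1.5 equiv), toluene, −78 °C; MeOH, then aqueous NaOH wash
Reagents that add atoms: none
Why: Corey–Bakshi–Shibata reduction with the enantiomeric catalyst, which should deliver hydride to the Re face of C1 (anti to the dienyl group) and give the cis-(1S) carbinol; this centre becomes C3 of the β-ring.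

Step 10
Reactants: 13 (1S,4R)-4-[(1E,3E)-5-(TBSO)-3-methylpenta-1,3-dien-1-yl]-3,5,5-trimethylcyclohex-2-en-1-ol
Product: 14 (1S,4R)-4-[(1E,3E)-5-hydroxy-3-methylpenta-1,3-dien-1-yl]-3,5,5-trimethylcyclohex-2-en-1-ol
Conditions: HF·pyridine, pyridine, THF, 0 °C to rt
Reagents that add atoms: none
Why: Fluoride-driven cleavage of the primary silyl ether under buffered conditions that should not ionise the ring allylic alcohol.

Step 11
Reactants: 14 (1S,4R)-4-[(1E,3E)-5-hydroxy-3-methylpenta-1,3-dien-1-yl]-3,5,5-trimethylcyclohex-2-en-1-ol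
Product: 15 (2E,4E)-5-[(1R,4S)-4-hydroxy-2,6,6-trimethylcyclohex-2-en-1-yl]-3-methylpenta-2,4-dienal
Conditions: TEMPO (0.1 equiv), PhI(OAc)2 (1.1 equiv), CH2Cl2, rt
Reagents that add atoms: none
Why: Oxoammonium (TEMPO/PhI(OAc)2) oxidation, which is selective for the unhindered primary dienylic alcohol over the hindered secondary ring carbinol and should stop at the aldehyde without touching the olefin geometry.

Step 12
Reactants: 15 (2E,4E)-5-[(1R,4S)-4-hydroxy-2,6,6-trimethylcyclohex-2-en-1-yl]-3-methylpenta-2,4-dienal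
Product: 16 (2E,4E)-5-[(4R)-4-hydroxy-2,6,6-trimethylcyclohex-1-en-1-yl]-3-methylpenta-2,4-dienal
Conditions: DBU (0.3 equiv), toluene, rt to 40 °C, argon, dark
Reagents that add atoms: none
Why: Base-mediated prototropic conjugation (the α-ionone to β-ionone type of shift): DBU removes the doubly allylic ring C1–H, which is vinylogously activated by the aldehyde, and reprotonation of the extended enolate at ring C3 moves the ring double bond into conjugation. The carbinol centre is untouched and becomes (4R), and the now superfluous C1 centre is erased.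

Step 13
Reactants: 16 (2E,4E)-5-[(4R)-4-hydroxy-2,6,6-trimethylcyclohex-1-en-1-yl]-3-methylpenta-2,4-dienal
Product: 17 (1R)-3,5,5-trimethyl-4-[(1E,3E)-3-methyl-5-oxopenta-1,3-dien-1-yl]cyclohex-3-en-1-yl hexadecanoate
Conditions: palmitoyl chloride, pyridine, DMAP (cat.), CH2Cl2, 0 °C
Reagents that add atoms: hexadecanoyl chloride CCCCCCCCCCCCCCCC(=O)Cl
Why: DMAP-catalysed O-acylation of the secondary alcohol with retention gives the (R)-palmitate that is C3 of the target; the acylation is placed after step 12 so that no acyloxy leaving group sits next to the carbanionic site during the double-bond shift.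

Step 14
Reactants: 17 (1R)-3,5,5-trimethyl-4-[(1E,3E)-3-methyl-5-oxopenta-1,3-dien-1-yl]cyclohex-3-en-1-yl hexadecanoate
Product: 18 (1R)-4-[(1E,3E)-5-hydroxy-3-methylpenta-1,3-dien-1-yl]-3,5,5-trimethylcyclohex-3-en-1-yl hexadecanoate
Conditions: NaBH4, THF/EtOH, −20 to 0 °C
Reagents that add atoms: none
Why: Borohydride 1,2-reduction of a polyenal to the allylic alcohol (as for retinal to retinol); the ester should not be reduced at this temperature.

Step 15
Reactants: 18 (1R)-4-[(1E,3E)-5-hydroxy-3-methylpenta-1,3-dien-1-yl]-3,5,5-trimethylcyclohex-3-en-1-yl hexadecanoate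
Product: 19 {(2E,4E)-5-[(4R)-4-(hexadecanoyloxy)-2,6,6-trimethylcyclohex-1-en-1-yl]-3-methylpenta-2,4-dien-1-yl}triphenylphosphonium bromide
Conditions: PPh3·HBr (1.05 equiv), CH2Cl2, 0 °C to rt
Reagents that add atoms: triphenylphosphine hydrobromide [Br-].c1ccc(cc1)[PH+](c1ccccc1)c1ccccc1
Why: The same alcohol-to-phosphonium conversion as in step 8, here on the acid-stable β-end group; the salt should be obtained mainly as the 9E isomer and purified by crystallisation.

Step 16
Reactants: 19 {(2E,4E)-5-[(4R)-4-(hexadecanoyloxy)-2,6,6-trimethylcyclohex-1-en-1-yl]-3-methylpenta-2,4-dien-1-yl}triphenylphosphonium bromide; 20 (2E,4E,6E)-2,7-dimethylocta-2,4,6-trienedial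
Product: 22 (3R)-3-(hexadecanoyloxy)-12'-apo-β-caroten-12'-al, via phosphonium ylide 21 (not isolated)
Conditions: 20 (3 equiv), 1,2-epoxybutane, reflux; then n-heptane, 80 °C (Z to E), chromatography
Reagents that add atoms: none
Why: Wittig olefination under neutral epoxide conditions (the epoxide takes up HBr and releases the ylide), which should spare the ester; the excess of dialdehyde favours mono-olefination, and the new C11=C12 bond is equilibrated thermally to E.

Step 17
Reactants: 12 {(2E,4E)-5-[(1R,4R)-4-(hexadecanoyloxy)-2,6,6-trimethylcyclohex-2-en-1-yl]-3-methylpenta-2,4-dien-1-yl}triphenylphosphonium bromide; 22 (3R)-3-(hexadecanoyloxy)-12'-apo-β-caroten-12'-al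
Product: 24 helenien, (3R,3'R,6'R)-β,ε-carotene-3,3'-diyl dihexadecanoate, via phosphonium ylide 23 (not isolated)
Conditions: 12 (1.3 equiv), 1,2-epoxybutane, reflux; then n-heptane, reflux (Z to E), crystallisation, argon, dark
Reagents that add atoms: none
Why: Second Wittig olefination under the same ester-compatible conditions joins the ε-C15 and C25 halves at C11'=C12'; thermal equilibration of the polyene should give the all-E isomer, and none of the three stereocentres is involved.

## Compound list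

1 | (2E)-3-methylpent-2-en-4-yn-1-ol | C#C/C(C)=C/CO | starting material
2 | tert-butyl(dimethyl){[(2E)-3-methylpent-2-en-4-yn-1-yl]oxy}silane | C#C/C(C)=C/CO[Si](C)(C)C(C)(C)C | intermediate
3 | 2,4,4-trimethylcyclopent-2-en-1-one | CC1=CC(C)(C)CC1=O | starting material
4 | chlorobis(cyclopentadienyl)[(1E,3E)-5-(TBSO)-3-methylpenta-1,3-dien-1-yl]zirconium (dienylzirconocene chloride) | Cl[Zr](C1C=CC=C1)(C1C=CC=C1)/C=C/C(C)=C/CO[Si](C)(C)C(C)(C)C | intermediate
5 | tert-butyl(dimethyl){[(2E,4E)-3-methyl-5-[(1R)-2,5,5-trimethyl-3-(trimethylsilyloxy)cyclopent-2-en-1-yl]penta-2,4-dien-1-yl]oxy}silane | CC(C)(C)[Si](C)(C)OC/C=C(C)/C=C/[C@H]1C(C)=C(O[Si](C)(C)C)CC1(C)C | intermediate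
6 | (1S,4R,5S)-4-[(1E,3E)-5-(TBSO)-3-methylpenta-1,3-dien-1-yl]-3,3,5-trimethyl-1-(trimethylsilyloxy)bicyclo[3.1.0]hexane (CH2 bridge trans to the dienyl group) | CC(C)(C)[Si](C)(C)OC/C=C(C)/C=C/[C@H]1[C@]2(C)C[C@]2(O[Si](C)(C)C)CC1(C)C | intermediate
7 | (4R)-3-chloro-4-[(1E,3E)-5-(TBSO)-3-methylpenta-1,3-dien-1-yl]-3,5,5-trimethylcyclohexan-1-one (β-chloroketone, C3 epimers) | CC(C)(C)[Si](C)(C)OC/C=C(C)/C=C/[C@H]1C(C)(Cl)CC(=O)CC1(C)C | intermediate
8 | (4R)-4-[(1E,3E)-5-(TBSO)-3-methylpenta-1,3-dien-1-yl]-3,5,5-trimethylcyclohex-2-en-1-one | CC(C)(C)[Si](C)(C)OC/C=C(C)/C=C/[C@H]1C(C)=CC(=O)CC1(C)C | intermediate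
9 | (1R,4R)-4-[(1E,3E)-5-(TBSO)-3-methylpenta-1,3-dien-1-yl]-3,5,5-trimethylcyclohex-2-en-1-ol (trans) | CC(C)(C)[Si](C)(C)OC/C=C(C)/C=C/[C@H]1C(C)=C[C@H](O)CC1(C)C | intermediate
10 | (1R,4R)-4-[(1E,3E)-5-(TBSO)-3-methylpenta-1,3-dien-1-yl]-3,5,5-trimethylcyclohex-2-en-1-yl hexadecanoate | CC(C)(C)[Si](C)(C)OC/C=C(C)/C=C/[C@H]1C(C)=C[C@H](OC(=O)CCCCCCCCCCCCCCC)CC1(C)C | intermediate
11 | (1R,4R)-4-[(1E,3E)-5-hydroxy-3-methylpenta-1,3-dien-1-yl]-3,5,5-trimethylcyclohex-2-en-1-yl hexadecanoate | OC/C=C(C)/C=C/[C@H]1C(C)=C[C@H](OC(=O)CCCCCCCCCCCCCCC)CC1(C)C | intermediate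
12 | {(2E,4E)-5-[(1R,4R)-4-(hexadecanoyloxy)-2,6,6-trimethylcyclohex-2-en-1-yl]-3-methylpenta-2,4-dien-1-yl}triphenylphosphonium bromide | [Br-].c1ccc(cc1)[P+](c1ccccc1)(c1ccccc1)C/C=C(C)/C=C/[C@H]1C(C)=C[C@H](OC(=O)CCCCCCCCCCCCCCC)CC1(C)C | intermediate
13 | (1S,4R)-4-[(1E,3E)-5-(TBSO)-3-methylpenta-1,3-dien-1-yl]-3,5,5-trimethylcyclohex-2-en-1-ol (cis) | CC(C)(C)[Si](C)(C)OC/C=C(C)/C=C/[C@H]1C(C)=C[C@@H](O)CC1(C)C | intermediate
14 | (1S,4R)-4-[(1E,3E)-5-hydroxy-3-methylpenta-1,3-dien-1-yl]-3,5,5-trimethylcyclohex-2-en-1-ol | OC/C=C(C)/C=C/[C@H]1C(C)=C[C@@H](O)CC1(C)C | intermediate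
15 | (2E,4E)-5-[(1R,4S)-4-hydroxy-2,6,6-trimethylcyclohex-2-en-1-yl]-3-methylpenta-2,4-dienal | O=C/C=C(C)/C=C/[C@H]1C(C)=C[C@@H](O)CC1(C)C | intermediate
16 | (2E,4E)-5-[(4R)-4-hydroxy-2,6,6-trimethylcyclohex-1-en-1-yl]-3-methylpenta-2,4-dienal | O=C/C=C(C)/C=C/C1=C(C)C[C@@H](O)CC1(C)C | intermediate
17 | (1R)-3,5,5-trimethyl-4-[(1E,3E)-3-methyl-5-oxopenta-1,3-dien-1-yl]cyclohex-3-en-1-yl hexadecanoate | O=C/C=C(C)/C=C/C1=C(C)C[C@@H](OC(=O)CCCCCCCCCCCCCCC)CC1(C)C | intermediate
18 | (1R)-4-[(1E,3E)-5-hydroxy-3-methylpenta-1,3-dien-1-yl]-3,5,5-trimethylcyclohex-3-en-1-yl hexadecanoate | OC/C=C(C)/C=C/C1=C(C)C[C@@H](OC(=O)CCCCCCCCCCCCCCC)CC1(C)C | intermediate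
19 | {(2E,4E)-5-[(4R)-4-(hexadecanoyloxy)-2,6,6-trimethylcyclohex-1-en-1-yl]-3-methylpenta-2,4-dien-1-yl}triphenylphosphonium bromide | [Br-].c1ccc(cc1)[P+](c1ccccc1)(c1ccccc1)C/C=C(C)/C=C/C1=C(C)C[C@@H](OC(=O)CCCCCCCCCCCCCCC)CC1(C)C | intermediate
20 | (2E,4E,6E)-2,7-dimethylocta-2,4,6-trienedial | O=C/C(C)=C/C=C/C=C(C)/C=O | starting material
21 | ylide of 19, (2E,4E)-5-[(4R)-4-(hexadecanoyloxy)-2,6,6-trimethylcyclohex-1-en-1-yl]-3-methylpenta-2,4-dienylidene(triphenyl)phosphorane | c1ccc(cc1)[P+](c1ccccc1)(c1ccccc1)[CH-]/C=C(C)/C=C/C1=C(C)C[C@@H](OC(=O)CCCCCCCCCCCCCCC)CC1(C)C | intermediate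
22 | (3R)-3-(hexadecanoyloxy)-12'-apo-β-caroten-12'-al, i.e. (1R)-3,5,5-trimethyl-4-[(1E,3E,5E,7E,9E,11E)-3,7,12-trimethyl-13-oxotrideca-1,3,5,7,9,11-hexaen-1-yl]cyclohex-3-en-1-yl hexadecanoate | O=C/C(C)=C/C=C/C=C(C)/C=C/C=C(C)/C=C/C1=C(C)C[C@@H](OC(=O)CCCCCCCCCCCCCCC)CC1(C)C | intermediate
23 | ylide of 12, (2E,4E)-5-[(1R,4R)-4-(hexadecanoyloxy)-2,6,6-trimethylcyclohex-2-en-1-yl]-3-methylpenta-2,4-dienylidene(triphenyl)phosphorane | c1ccc(cc1)[P+](c1ccccc1)(c1ccccc1)[CH-]/C=C(C)/C=C/[C@H]1C(C)=C[C@H](OC(=O)CCCCCCCCCCCCCCC)CC1(C)C | intermediate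
24 | helenien, (3R,3'R,6'R)-β,ε-carotene-3,3'-diyl dihexadecanoate | CCCCCCCCCCCCCCCC(=O)O[C@@H]1CC(C)=C(/C=C/C(C)=C/C=C/C(C)=C/C=C/C=C(C)/C=C/C=C(C)/C=C/[C@H]2C(C)=C[C@H](OC(=O)CCCCCCCCCCCCCCC)CC2(C)C)C(C)(C)C1 | target

## Step count and risks

Total step count: 17. Longest linear sequence: 13 steps (steps 1–4 and 9–17); the ε-branch (steps 5–8) joins in step 17.

The three steps most likely to fail:

1. Step 2. Carbometalation of the α-methylated, γ-quaternary enone by the dienylcopper species may be too slow, so that uncatalysed racemic addition, dienyl homocoupling or protonolysis of 4 takes over and the enantiomeric purity of 5 suffers. The fallback sets out from 2 and comes back at 5. The dienylzirconocene 4 made from 2 is added instead to commercial 4,4-dimethylcyclopent-2-en-1-one under Rh(I)/BINAP catalysis with TMSCl (the closest precedent for alkenylzirconocenes with silyl trapping; BINAP antipode chosen for the same facial sense). This should give tert-butyl(dimethyl){[(2E,4E)-5-[(1S)-5,5-dimethyl-3-(trimethylsilyloxy)cyclopent-2-en-1-yl]-3-methylpenta-2,4-dien-1-yl]oxy}silane F1. MeLi (THF, 0 °C) turns F1 into its lithium enolate, which MeI methylates regiospecifically to the trans ketone (2S,3S)-3-[(1E,3E)-5-(TBSO)-3-methylpenta-1,3-dien-1-yl]-2,4,4-trimethylcyclopentan-1-one F2. Thermodynamic silylation of F2 (TMSCl, Et3N, DMF, 80 °C) gives the tetrasubstituted enol ether 5.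

2. Step 12. The dienal may undergo aldol-type self-condensation, Z/E scrambling at C9=C10 through the γ-dienolate, or incomplete migration of the ring double bond. The fallback sets out from 8 and comes back at 18, moving the double bond before the carbinol is made. Kinetic deconjugation of 8 (KHMDS, THF, −78 °C, inverse quench into AcOH) should give the achiral β,γ-enone 4-[(1E,3E)-5-(TBSO)-3-methylpenta-1,3-dien-1-yl]-3,5,5-trimethylcyclohex-3-en-1-one F3. A ketoreductase selected for the (R)-alcohol (NADP+, iPrOH, buffer pH 7) reduces F3 to (1R)-4-[(1E,3E)-5-(TBSO)-3-methylpenta-1,3-dien-1-yl]-3,5,5-trimethylcyclohex-3-en-1-ol F4. Acylation with palmitoyl chloride (pyridine, DMAP) gives (1R)-4-[(1E,3E)-5-(TBSO)-3-methylpenta-1,3-dien-1-yl]-3,5,5-trimethylcyclohex-3-en-1-yl hexadecanoate F5, and HF·pyridine removes the silyl group to give 18.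

3. Step 9. Facial selectivity may erode if the catalyst and the intrinsic preference of the substrate oppose one another, and hydroboration of the diene may intrude if the reduction is slow. The fallback sets out from 9 and comes back at 13. Mitsunobu inversion of the trans alcohol 9 with 4-nitrobenzoic acid (PPh3, DIAD, toluene, 0 °C) should give (1S,4R)-4-[(1E,3E)-5-(TBSO)-3-methylpenta-1,3-dien-1-yl]-3,5,5-trimethylcyclohex-2-en-1-yl 4-nitrobenzoate F6, and methanolysis (K2CO3, MeOH) gives 13. If it is step 5 that turns out to be the mismatched case, the same pair of operations run from 13 would give 9.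

## Further compounds

F1 | step 2 | tert-butyl(dimethyl){[(2E,4E)-5-[(1S)-5,5-dimethyl-3-(trimethylsilyloxy)cyclopent-2-en-1-yl]-3-methylpenta-2,4-dien-1-yl]oxy}silane | CC(C)(C)[Si](C)(C)OC/C=C(C)/C=C/[C@H]1C=C(O[Si](C)(C)C)CC1(C)C
F2 | step 2 | (2S,3S)-3-[(1E,3E)-5-(TBSO)-3-methylpenta-1,3-dien-1-yl]-2,4,4-trimethylcyclopentan-1-one | CC(C)(C)[Si](C)(C)OC/C=C(C)/C=C/[C@H]1[C@H](C)C(=O)CC1(C)C
F3 | step 12 | 4-[(1E,3E)-5-(TBSO)-3-methylpenta-1,3-dien-1-yl]-3,5,5-trimethylcyclohex-3-en-1-one | CC(C)(C)[Si](C)(C)OC/C=C(C)/C=C/C1=C(C)CC(=O)CC1(C)C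
F4 | step 12 | (1R)-4-[(1E,3E)-5-(TBSO)-3-methylpenta-1,3-dien-1-yl]-3,5,5-trimethylcyclohex-3-en-1-ol | CC(C)(C)[Si](C)(C)OC/C=C(C)/C=C/C1=C(C)C[C@@H](O)CC1(C)C
F5 | step 12 | (1R)-4-[(1E,3E)-5-(TBSO)-3-methylpenta-1,3-dien-1-yl]-3,5,5-trimethylcyclohex-3-en-1-yl hexadecanoate | CC(C)(C)[Si](C)(C)OC/C=C(C)/C=C/C1=C(C)C[C@@H](OC(=O)CCCCCCCCCCCCCCC)CC1(C)C
F6 | step 9 | (1S,4R)-4-[(1E,3E)-5-(TBSO)-3-methylpenta-1,3-dien-1-yl]-3,5,5-trimethylcyclohex-2-en-1-yl 4-nitrobenzoate | CC(C)(C)[Si](C)(C)OC/C=C(C)/C=C/[C@H]1C(C)=C[C@@H](OC(=O)c2ccc(cc2)[N+](=O)[O-])CC1(C)C
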